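**Retrosynthetic overview**
- The target is reached from a tris-TBS ketone by fluoride desilylation; the ketone comes from oxidation of a C1 carbinol, which comes from hydrogenation of a C2=C3 alkene.
- Ring A (C1–C2–C3–C4–C4a–C8a) is disconnected at C1–C8a and C4–C4a by a catalytic enantioselective Diels–Alder reaction of 1,4-benzoquinone with a (1E,3E)-1-silyloxy-4-naphthylbutadiene.
- The enabling feature is ring B (C4a–C5–C6–C7–C8–C8a): oxygen at C5 and C8 in para relation and hydrogen at C6/C7 make it a reduced p-benzoquinone fused through C4a–C8a, and ring A carries its only substituents (O at C1, aryl at C4) 1,4 across C2–C3. The symmetric quinone removes any regiochemical question.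
- The diene comes from a naphthaldehyde and acrolein (phosphoniosilylation–Wittig); the aldehyde comes from 1,5-dimethoxynaphthalene by formylation and para-selective O-demethylation.
- Ring order: the naphthalene and the six-membered quinone carbocycle are bought; ring A is closed by the cycloaddition; ring B is aromatised in the same flask.

Key step: step 5

Assumption: the oxazaborolidinium catalyst is used as the enantiomer that delivers the (4aS,5R,8S,8aS) cycloadduct; either enantiomer is made the same way from the corresponding diphenylprolinol.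

**Step 1**
Reactants: 1 1,5-dimethoxynaphthalene
Product: 2 4,8-dimethoxy-1-naphthaldehyde
Conditions: POCl3, DMF, 0 → 90 °C; then ice–water
Reagents that add atoms: N,N-dimethylformamide CN(C)C=O; water O
Why: Vilsmeier–Haack formylation para to a methoxy group; the two such positions of symmetric 1 are identical, so a single aldehyde should form.

**Step 2**
Reactants: 2 4,8-dimethoxy-1-naphthaldehyde
Product: 3 4-hydroxy-8-methoxy-1-naphthaldehyde
Conditions: NaSEt, DMF, 110 °C; then aq. HCl
Reagents that add atoms: none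
Why: SN2 O-demethylation by thiolate should take only the 4-methoxy group, whose naphthoxide is conjugated with the formyl group (vinylogous carboxylate), while the peri 8-methoxy group is not conjugated and is shielded.

**Step 3**
Reactants: 3 4-hydroxy-8-methoxy-1-naphthaldehyde
Product: 4 4-(tert-butyldimethylsilyloxy)-8-methoxy-1-naphthaldehyde
Conditions: TBSCl, imidazole, DMF, rt
Reagents that add atoms: tert-butyldimethylsilyl chloride CC(C)(C)[Si](C)(C)Cl
Why: Standard silylation of a phenol, which masks the acidic naphthol for the ylide and Lewis acid steps.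

**Step 4**
Reactants: 4 4-(tert-butyldimethylsilyloxy)-8-methoxy-1-naphthaldehyde; 5 acrolein
Product: 8 (1E,3E)-1-[4-(tert-butyldimethylsilyloxy)-8-methoxynaphthalen-1-yl]-4-(triethylsilyloxy)buta-1,3-diene, via silyloxyallyl phosphonium triflate 6 (not isolated), via phosphonium ylide 7 (not isolated)
Conditions: 5, PPh3, TESOTf, THF, rt; n-BuLi, −78 °C; then 4, −78 °C → rt; crude diene: (PhS)2 (5 mol%), visible light, PhH, rt
Reagents that add atoms: triethylsilyl triflate CC[Si](CC)(CC)OS(=O)(=O)C(F)(F)F
Why: Phosphoniosilylation of s-trans acrolein should give the (E)-silyl enol ether phosphonium salt, whose ylide undergoes Wittig olefination with 4, and the thiyl-radical equilibration should convert the 3Z isomer into the more stable 3E diene.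

**Step 5**
Reactants: 8 (1E,3E)-1-[4-(tert-butyldimethylsilyloxy)-8-methoxynaphthalen-1-yl]-4-(triethylsilyloxy)buta-1,3-diene; 9 1,4-benzoquinone
Product: 11 (1R,4R)-5,8-bis(tert-butyldimethylsilyloxy)-4-[4-(tert-butyldimethylsilyloxy)-8-methoxynaphthalen-1-yl]-1-(triethylsilyloxy)-1,4-dihydronaphthalene (1,4-cis), via cis-fused Diels–Alder adduct 10 (not isolated)
Conditions: 9 (1.0 equiv), 8 (1.1 equiv), 3,3-diphenyl-1-(o-tolyl)tetrahydro-1H,3H-pyrrolo[1,2-c][1,3,2]oxazaborole·HNTf2 (20 mol%) of the enantiomeric series that gives (4aS,5R,8S,8aS)-10, CH2Cl2, −78 °C; then Et3N, TBSOTf, −78 → 0 °C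
Reagents that add atoms: tert-butyldimethylsilyl triflate CC(C)(C)[Si](C)(C)OS(=O)(=O)C(F)(F)F
Why: The oxazaborolidinium ion binds one carbonyl oxygen of 9 and lowers the LUMO of the adjacent C=C, which should add the electron-rich diene 8 in a concerted, asynchronous, endo Diels–Alder reaction that forms C1–C8a and C4–C4a together; the closest known reaction type is the oxazaborolidinium-catalysed enantioselective Diels–Alder reaction of 1,4-quinones with silyloxy dienes. Ring A is closed by this intermolecular (4+2) cycloaddition, and ring B is then aromatised in the same flask by amine-mediated double enolisation with O-silylation, which erases the two ring-fusion centres. C4 (and C1, which is oxidised away later) is set by the catalyst: it shields one face of the bound quinone while the silyloxy group polarises the diene so that the aryl-bearing terminus bonds first to the carbon β to the bound carbonyl, and this alignment, the endo rule and the E,E geometry should turn the face selection into one configuration at C4 with C1–O and C4–aryl cis. Regiochemistry needs no control because 9 is symmetric, only the (1E,3E) isomer of 8 can reach the s-cis geometry, and with near-equimolar amounts at −78 °C the hindered ene-dione of 10 should not add a second diene. Soft enolisation with Et3N/TBSOTf is chosen so that the β-silyloxy group at C1 is not eliminated and the air-sensitive free hydroquinone never appears.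

**Step 6**
Reactants: 11 (1R,4R)-5,8-bis(tert-butyldimethylsilyloxy)-4-[4-(tert-butyldimethylsilyloxy)-8-methoxynaphthalen-1-yl]-1-(triethylsilyloxy)-1,4-dihydronaphthalene
Product: 12 (1R,4R)-5,8-bis(tert-butyldimethylsilyloxy)-4-[4-(tert-butyldimethylsilyloxy)-8-methoxynaphthalen-1-yl]-1-(triethylsilyloxy)-1,2,3,4-tetrahydronaphthalene
Conditions: H2 (1 atm), PtO2 (5 mol%), EtOAc, rt
Reagents that add atoms: none
Why: Heterogeneous hydrogenation of the cis-disubstituted C2=C3 alkene; platinum is chosen over palladium to limit hydrogenolysis of the allylic, benzylic C1–O bond and double-bond migration, and C1 and C4 are not touched.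

**Step 7**
Reactants: 12 (1R,4R)-5,8-bis(tert-butyldimethylsilyloxy)-4-[4-(tert-butyldimethylsilyloxy)-8-methoxynaphthalen-1-yl]-1-(triethylsilyloxy)-1,2,3,4-tetrahydronaphthalene
Product: 13 (1R,4R)-5,8-bis(tert-butyldimethylsilyloxy)-4-[4-(tert-butyldimethylsilyloxy)-8-methoxynaphthalen-1-yl]-1,2,3,4-tetrahydronaphthalen-1-ol
Conditions: HF·pyridine, pyridine, THF, 0 °C
Reagents that add atoms: none
Why: Buffered acidic fluoride should cleave the alkyl triethylsilyl ether much faster than the three aryl TBS ethers, and the pyridine buffer avoids ionisation at benzylic C1.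

**Step 8**
Reactants: 13 (1R,4R)-5,8-bis(tert-butyldimethylsilyloxy)-4-[4-(tert-butyldimethylsilyloxy)-8-methoxynaphthalen-1-yl]-1,2,3,4-tetrahydronaphthalen-1-ol
Product: 14 (R)-5,8-bis(tert-butyldimethylsilyloxy)-4-[4-(tert-butyldimethylsilyloxy)-8-methoxynaphthalen-1-yl]-3,4-dihydronaphthalen-1(2H)-one
Conditions: DMP (1,1,1-triacetoxy-1,1-dihydro-1,2-benziodoxol-3(1H)-one), pyridine, CH2Cl2, 0 °C → rt
Reagents that add atoms: none
Why: Dess–Martin oxidation of the secondary benzylic alcohol under buffered, non-enolising conditions removes the C1 stereocentre and leaves C4 and the silyl ethers untouched.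

**Step 9**
Reactants: 14 (R)-5,8-bis(tert-butyldimethylsilyloxy)-4-[4-(tert-butyldimethylsilyloxy)-8-methoxynaphthalen-1-yl]-3,4-dihydronaphthalen-1(2H)-one
Product: 15 (R)-5,8-dihydroxy-4-(4-hydroxy-8-methoxynaphthalen-1-yl)-3,4-dihydronaphthalen-1(2H)-one (target)
Conditions: TBAF, AcOH (1:1), THF, 0 °C, argon, exclusion of light
Reagents that add atoms: none
Why: Fluoride cleavage of the three aryl silyl ethers; acetic acid keeps the phenols protonated so that the hydroquinone is not air-oxidised and the benzylic C4–H ortho to the aryl ketone is not enolised.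

**Compound list**
1 | 1,5-dimethoxynaphthalene | COc1cccc2c(OC)cccc12 | starting material
2 | 4,8-dimethoxy-1-naphthaldehyde | COc1cccc2c(OC)ccc(C=O)c12 | intermediate
3 | 4-hydroxy-8-methoxy-1-naphthaldehyde | COc1cccc2c(O)ccc(C=O)c12 | intermediate
4 | 4-(tert-butyldimethylsilyloxy)-8-methoxy-1-naphthaldehyde | COc1cccc2c(O[Si](C)(C)C(C)(C)C)ccc(C=O)c12 | intermediate
5 | acrolein | C=CC=O | starting material
6 | (E)-[3-(triethylsilyloxy)prop-2-en-1-yl]triphenylphosphonium triflate | CC[Si](CC)(CC)O/C=C/C[P+](c1ccccc1)(c1ccccc1)c1ccccc1.[O-]S(=O)(=O)C(F)(F)F | intermediate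
7 | (E)-[3-(triethylsilyloxy)prop-2-en-1-ylidene]triphenylphosphorane | CC[Si](CC)(CC)O/C=C/C=P(c1ccccc1)(c1ccccc1)c1ccccc1 | intermediate
8 | (1E,3E)-1-[4-(tert-butyldimethylsilyloxy)-8-methoxynaphthalen-1-yl]-4-(triethylsilyloxy)buta-1,3-diene | COc1cccc2c(O[Si](C)(C)C(C)(C)C)ccc(/C=C/C=C/O[Si](CC)(CC)CC)c12 | intermediate
9 | 1,4-benzoquinone | O=C1C=CC(=O)C=C1 | starting material
10 | (4aS,5R,8S,8aS)-8-[4-(tert-butyldimethylsilyloxy)-8-methoxynaphthalen-1-yl]-5-(triethylsilyloxy)-4a,5,8,8a-tetrahydronaphthalene-1,4-dione (cis-fused; H-4a, H-5, H-8, H-8a on one face) | COc1cccc2c(O[Si](C)(C)C(C)(C)C)ccc([C@H]3C=C[C@@H](O[Si](CC)(CC)CC)[C@H]4C(=O)C=CC(=O)[C@H]43)c12 | intermediate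
11 | (1R,4R)-5,8-bis(tert-butyldimethylsilyloxy)-4-[4-(tert-butyldimethylsilyloxy)-8-methoxynaphthalen-1-yl]-1-(triethylsilyloxy)-1,4-dihydronaphthalene | COc1cccc2c(O[Si](C)(C)C(C)(C)C)ccc([C@H]3C=C[C@@H](O[Si](CC)(CC)CC)c4c(O[Si](C)(C)C(C)(C)C)ccc(O[Si](C)(C)C(C)(C)C)c43)c12 | intermediate
12 | (1R,4R)-5,8-bis(tert-butyldimethylsilyloxy)-4-[4-(tert-butyldimethylsilyloxy)-8-methoxynaphthalen-1-yl]-1-(triethylsilyloxy)-1,2,3,4-tetrahydronaphthalene | COc1cccc2c(O[Si](C)(C)C(C)(C)C)ccc([C@H]3CC[C@@H](O[Si](CC)(CC)CC)c4c(O[Si](C)(C)C(C)(C)C)ccc(O[Si](C)(C)C(C)(C)C)c43)c12 | intermediate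
13 | (1R,4R)-5,8-bis(tert-butyldimethylsilyloxy)-4-[4-(tert-butyldimethylsilyloxy)-8-methoxynaphthalen-1-yl]-1,2,3,4-tetrahydronaphthalen-1-ol | COc1cccc2c(O[Si](C)(C)C(C)(C)C)ccc([C@H]3CC[C@@H](O)c4c(O[Si](C)(C)C(C)(C)C)ccc(O[Si](C)(C)C(C)(C)C)c43)c12 | intermediate
14 | (R)-5,8-bis(tert-butyldimethylsilyloxy)-4-[4-(tert-butyldimethylsilyloxy)-8-methoxynaphthalen-1-yl]-3,4-dihydronaphthalen-1(2H)-one | COc1cccc2c(O[Si](C)(C)C(C)(C)C)ccc([C@H]3CCC(=O)c4c(O[Si](C)(C)C(C)(C)C)ccc(O[Si](C)(C)C(C)(C)C)c43)c12 | intermediate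
15 | (R)-5,8-dihydroxy-4-(4-hydroxy-8-methoxynaphthalen-1-yl)-3,4-dihydronaphthalen-1(2H)-one | COc1cccc2c(O)ccc([C@H]3CCC(=O)c4c(O)ccc(O)c43)c12 | target

**Summary**
Total step count: 9. Longest linear sequence: 9 steps (1 → 15); 5 and 9 enter directly.

**Steps most likely to fail**

Step 5. The catalyst may discriminate poorly between the two faces of the bound quinone with this bulky aryl diene, or the addition may become a stepwise Mukaiyama–Michael reaction that stops before ring closure. The fallback replaces catalyst control by auxiliary control; it sets out from 8 and returns at 13. The silyl dienol ether 8 is cleaved with MeLi (THF, −78 → 0 °C) to the lithium dienolate, which is O-acylated with (S)-O-methylmandeloyl chloride to give (1E,3E)-4-[4-(tert-butyldimethylsilyloxy)-8-methoxynaphthalen-1-yl]buta-1,3-dien-1-yl (S)-2-methoxy-2-phenylacetate F1. Thermal Diels–Alder reaction of F1 with 9 (toluene, 0 °C → rt), in which the auxiliary shields one diene face, should give the cis-fused endo adduct mandelate F2. Aromatising silylation as in step 5 (Et3N, TBSOTf) should give the 1,4-dihydronaphthalene mandelate F3. At this stage the products of the two facial modes are diastereomers and can be separated, so stereochemical purity does not rest on the level of induction; the (R)-auxiliary would be used if the major isomer had the opposite ring configuration. Hydrogenation (H2, PtO2, EtOAc) should give the tetrahydronaphthalene mandelate F4, and reductive removal of the ester (DIBAL, CH2Cl2, −78 °C) gives 13.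

Step 4. Geometric control at the new C3=C4 bond may be poor with the semi-stabilised ylide, and attack on the peri-hindered aldehyde may be slow.

Step 6. Hydrogenolysis of the allylic, benzylic C1–O bond, or loss of silanol and dehydrogenation to a naphthalene, may compete with saturation of the alkene. The fallback replaces reduction and oxidation by a redox-neutral isomerisation; it sets out from 11 and returns at 14. The allyl silyl ether 11 is isomerised with [Ir(cod)(PMePh2)2]PF6 (activated with H2, then degassed; THF, rt) by a 1,3-hydrogen shift from C1 to C3 to the silyl enol ether (R)-5,8-bis(tert-butyldimethylsilyloxy)-1-[4-(tert-butyldimethylsilyloxy)-8-methoxynaphthalen-1-yl]-4-(triethylsilyloxy)-1,2-dihydronaphthalene F5. Mild hydrolysis (AcOH/THF/H2O, rt) then gives ketone 14, which makes steps 7 and 8 unnecessary.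

**Further compounds**
F1 | step 5 | (1E,3E)-4-[4-(tert-butyldimethylsilyloxy)-8-methoxynaphthalen-1-yl]buta-1,3-dien-1-yl (S)-2-methoxy-2-phenylacetate | COc1cccc2c(O[Si](C)(C)C(C)(C)C)ccc(/C=C/C=C/OC(=O)[C@@H](OC)c3ccccc3)c12
F2 | step 5 | (4aS,5R,8S,8aS)-8-[4-(tert-butyldimethylsilyloxy)-8-methoxynaphthalen-1-yl]-1,4-dioxo-1,4,4a,5,8,8a-hexahydronaphthalen-5-yl (S)-2-methoxy-2-phenylacetate | COc1cccc2c(O[Si](C)(C)C(C)(C)C)ccc([C@H]3C=C[C@@H](OC(=O)[C@@H](OC)c5ccccc5)[C@H]4C(=O)C=CC(=O)[C@H]43)c12
F3 | step 5 | (1R,4R)-5,8-bis(tert-butyldimethylsilyloxy)-4-[4-(tert-butyldimethylsilyloxy)-8-methoxynaphthalen-1-yl]-1,4-dihydronaphthalen-1-yl (S)-2-methoxy-2-phenylacetate | COc1cccc2c(O[Si](C)(C)C(C)(C)C)ccc([C@H]3C=C[C@@H](OC(=O)[C@@H](OC)c5ccccc5)c4c(O[Si](C)(C)C(C)(C)C)ccc(O[Si](C)(C)C(C)(C)C)c43)c12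
F4 | step 5 | (1R,4R)-5,8-bis(tert-butyldimethylsilyloxy)-4-[4-(tert-butyldimethylsilyloxy)-8-methoxynaphthalen-1-yl]-1,2,3,4-tetrahydronaphthalen-1-yl (S)-2-methoxy-2-phenylacetate | COc1cccc2c(O[Si](C)(C)C(C)(C)C)ccc([C@H]3CC[C@@H](OC(=O)[C@@H](OC)c5ccccc5)c4c(O[Si](C)(C)C(C)(C)C)ccc(O[Si](C)(C)C(C)(C)C)c43)c12
F5 | step 6 | (R)-5,8-bis(tert-butyldimethylsilyloxy)-1-[4-(tert-butyldimethylsilyloxy)-8-methoxynaphthalen-1-yl]-4-(triethylsilyloxy)-1,2-dihydronaphthalene | COc1cccc2c(O[Si](C)(C)C(C)(C)C)ccc([C@H]3CC=C(O[Si](CC)(CC)CC)c4c(O[Si](C)(C)C(C)(C)C)ccc(O[Si](C)(C)C(C)(C)C)c43)c12
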